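The route rests on the 1,5-relationship between the C2 carboxyl carbon and C5 (through C3 and C4) in a ring where O1 and ring A already join C2 to C5. Esterifying that carboxyl onto a C5 carbinol gives a seven-membered 1,4-benzodioxepin-3-one whose enolate has C2 and C3 at the termini of an allyl ester. One Ireland–Claisen shift of its silyl ketene acetal forms C2–C3, exchanges the lactone for the oxepine, frees the C2 acid and sets C2 and C3 from the single C5 stereocentre. The precursor is the (5S)-lactone with an (E)-1-(methoxycarbonyl)-2-phenylethenyl group at C5 and a methoxymethyl-protected 4-hydroxyphenyl group at C2.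

Key step: step 7

Assumption: the sense of induction of the chromium ligand in step 4 is not secure for this aldehyde (the (R)-ligand is written; its antipode is used if a pilot run gives the (R)-carbinol), and the 3,4-trans arrangement of the target is taken to be the more stable one at the epimerisable C4.

Step 1
Reactants: 1 methyl (E)-cinnamate
Product: 3 methyl (Z)-2-bromo-3-phenylprop-2-enoate, via dibromo ester 2 (not isolated)
Conditions: Br2, CH2Cl2, 0 °C → rt; then Et3N, 0 °C → rt
Reagents that add atoms: bromine, BrBr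
Why: Alkene bromination followed by base-mediated dehydrobromination through the acidic α-hydrogen should give mainly the more stable (Z)-bromide with phenyl trans to the ester, the minor (E)-isomer being removed by chromatography.

Step 2
Reactants: 4 methyl 4-hydroxymandelate (racemic)
Product: 5 methyl 2-hydroxy-2-[4-(methoxymethoxy)phenyl]acetate (racemic)
Conditions: MOMCl, K2CO3, acetone, 0 °C → rt
Reagents that add atoms: chloromethyl methyl ether, COCCl
Why: Williamson-type O-alkylation of the phenoxide, the only group that carbonate deprotonates, leaves the secondary alcohol free.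

Step 3
Reactants: 5 methyl 2-hydroxy-2-[4-(methoxymethoxy)phenyl]acetate; 6 2-hydroxy-4,6-dimethoxybenzaldehyde
Product: 7 methyl 2-(2-formyl-3,5-dimethoxyphenoxy)-2-[4-(methoxymethoxy)phenyl]acetate (racemic)
Conditions: PPh3, diisopropyl azodicarboxylate, THF, 0 °C → rt
Reagents that add atoms: none
Why: Mitsunobu etherification of the acidic phenol with the activated α-hydroxy ester makes the O1–C2 bond before any allylic ester exists, so no phenoxide is ever set free beside the enoate; the new centre is racemic, which does not matter because it becomes planar in step 7.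

Step 4
Reactants: 7 methyl 2-(2-formyl-3,5-dimethoxyphenoxy)-2-[4-(methoxymethoxy)phenyl]acetate; 3 methyl (Z)-2-bromo-3-phenylprop-2-enoate
Product: 9 methyl (2E)-2-[(S)-hydroxy(2,4-dimethoxy-6-{2-methoxy-1-[4-(methoxymethoxy)phenyl]-2-oxoethoxy}phenyl)methyl]-3-phenylprop-2-enoate (both epimers at the aryloxyacetate carbon), via silyl ether 8 (not isolated)
Conditions: CrCl2 (15 mol %), (R)-N-[2-(4-isopropyl-4,5-dihydro-1,3-oxazol-2-yl)-6-methoxyphenyl]methanesulfonamide (17 mol %), Et3N, NiCl2·(2,9-dimethyl-1,10-phenanthroline) (3 mol %), Mn, Me3SiCl, LiCl, MeCN, rt; then K2CO3, MeOH, 0 °C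
Reagents that add atoms: none
Why: Catalytic asymmetric Nozaki–Hiyama–Kishi coupling, in which zerovalent nickel inserts into the C–Br bond, the alkenyl group passes with retention to ligand-bound trivalent chromium (phenyl stays trans to the ester, also the thermodynamically preferred geometry) and adds to one face of the aldehyde under ligand control to set the (S)-carbinol.

Step 5
Reactants: 9 the (S,E)-hydroxy diester
Product: 10 2-{2-[(1S,2E)-1-hydroxy-2-(methoxycarbonyl)-3-phenylprop-2-en-1-yl]-3,5-dimethoxyphenoxy}-2-[4-(methoxymethoxy)phenyl]acetic acid (both C2 epimers)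
Conditions: LiOH·H2O (1.2 equiv), THF/H2O, 0 °C; then aq. HCl to pH 4, 0 °C
Reagents that add atoms: lithium hydroxide, [Li+].[OH-]
Why: Chemoselective saponification, since the α-aryloxy arylacetate ester is inductively activated whereas the α-branched cinnamate ester is conjugated and hindered, so one equivalent of hydroxide at 0 °C should cleave only the former.

Step 6
Reactants: 10 the hydroxy acid
Product: 11 methyl (2E)-2-{(5S)-6,8-dimethoxy-2-[4-(methoxymethoxy)phenyl]-3-oxo-2,3-dihydro-5H-1,4-benzodioxepin-5-yl}-3-phenylprop-2-enoate (both C2 epimers)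
Conditions: 2-methyl-6-nitrobenzoic anhydride, DMAP, Et3N, CH2Cl2 (2 mM, slow addition), rt
Reagents that add atoms: none
Why: Shiina lactonisation through the mixed anhydride closes the seven-membered ring (7-exo-trig at the acyl carbon) under non-acidic conditions that spare the ionisable C5–O bond; C5 is untouched and C2 stays an inconsequential epimer mixture.

Step 7
Reactants: 11 the (5S)-benzodioxepinone
Product: 14 (2S,3R)-6,8-dimethoxy-4-(methoxycarbonyl)-2-[4-(methoxymethoxy)phenyl]-3-phenyl-2,3-dihydro-1-benzoxepine-2-carboxylic acid, via silyl ketene acetal 12 (not isolated), via silyl ester 13 (not isolated)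
Conditions: Me3SiCl (3 equiv, premixed with Et3N), KN(SiMe3)2 (1.3 equiv), toluene/THF, −78 °C → rt (to 60 °C if required); then H2O, extraction into aq. NaHCO3 and acidification to pH 3
Reagents that add atoms: none
Why: KN(SiMe3)2 removes the C2–H (α to the lactone carbonyl, benzylic and α-aryloxy, far more acidic than any other C–H) in the presence of Me3SiCl, so the enolate is trapped at once as the ring-fixed silyl ketene acetal 12, which on warming undergoes the [3,3] shift across C2=C3–O4–C5–C=C, forming C2–C3 as O4–C5 breaks and giving silyl ester 13, hydrolysed to 14 on work-up; the closest known reaction type is the Ireland–Claisen rearrangement of alkenyl-substituted lactone ketene acetals to cycloalkene carboxylic acids. The seven-membered lactone is thereby exchanged for the seven-membered oxepine ring, closed at the alkene terminus in a formal 7-endo-trig sense within a six-atom array that the O1/ring A tether between C2 and C5 forces into a boat. C2 is controlled by the C5 stereocentre: the alkenyl group is held over one face of the planar ketene acetal and the suprafacial shift transfers (5S) to (2S), both C2 epimers of 11 converging because C2 is planar in 12. C3 is controlled by the alkene geometry: in the boat the (E)-alkene places phenyl inside, next to ring A, which puts it cis to the C2 aryl group (3R), whereas a (Z)-alkene would give the C3 epimer, so the geometric purity of 11 matters. The step needs the concerted shift to outrun heterolysis of the C5–O bond, which is benzylic to the trioxygenated ring A and would lead to a dihydrobenzofuran by [1,3] collapse or to stereochemical leakage; the electron-poor enoate at C5 disfavours the cation, the low-polarity medium disfavours ion pairs, and the small Me3Si group limits the eclipsing with the C4 ester across the boat. Polar character in the transition state is tolerable, since bond formation from the ketene acetal carbon to the β-carbon of the enoate ahead of C–O cleavage leads to the same product through the same tethered geometry.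

Step 8
Reactants: 14 the (2S,3R)-acid
Product: 15 2-(4-methoxybenzyl) 4-methyl (2S,3R)-6,8-dimethoxy-2-[4-(methoxymethoxy)phenyl]-3-phenyl-2,3-dihydro-1-benzoxepine-2,4-dicarboxylate
Conditions: 4-methoxybenzyl chloride, K2CO3, DMF, rt
Reagents that add atoms: 4-methoxybenzyl chloride, COc1ccc(CCl)cc1
Why: SN2 O-alkylation of the carboxylate masks the hindered acid so that it cannot bind the copper catalyst, lactonise onto C5 or take part in acyl transfer during amide formation; no stereocentre is touched.

Step 9
Reactants: 15 the enoate diester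
Product: 17 2-(4-methoxybenzyl) 4-methyl (2S,3S)-5-hydroxy-6,8-dimethoxy-2-[4-(methoxymethoxy)phenyl]-3-phenyl-2,3,4,5-tetrahydro-1-benzoxepine-2,4-dicarboxylate (C4/C5 epimer mixture), via pinacol boronate 16 (not isolated)
Conditions: CuCl (10 mol %), NaOtBu (15 mol %), Xantphos (10 mol %), B2pin2 (1.5 equiv), MeOH (3 equiv), THF, rt → 40 °C; then NaBO3·4H2O, THF/H2O, rt
Reagents that add atoms: sodium perborate tetrahydrate, [Na+].[O-]B1OO1.O.O.O.O
Why: Copper-catalysed conjugate borylation places boron on the β-carbon C5 of the enoate and perborate oxidises the C–B bond with retention under nearly neutral conditions that avoid β-elimination; the centres formed at C4 and C5 are mixtures, which is immaterial because C5 becomes a ketone and C4 is equilibrated later.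

Step 10
Reactants: 17 the β-hydroxy ester
Product: 18 2-(4-methoxybenzyl) 4-methyl (2S,3S)-6,8-dimethoxy-2-[4-(methoxymethoxy)phenyl]-5-oxo-3-phenyl-2,3,4,5-tetrahydro-1-benzoxepine-2,4-dicarboxylate (C4 epimers interconverting through the enol)
Conditions: Dess–Martin periodinane, CH2Cl2, 0 °C → rt
Reagents that add atoms: none
Why: Dess–Martin oxidation of the secondary benzylic alcohol gives the C5 aryl ketone, and the resulting β-keto ester makes C4 epimerisable.

Step 11
Reactants: 19 (tert-butyldimethylsilyloxy)acetaldehyde; 20 ethyl 2-(triphenylphosphoranylidene)propanoate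
Product: 21 ethyl (2E)-4-[(tert-butyldimethylsilyl)oxy]-2-methylbut-2-enoate
Conditions: CH2Cl2, rt
Reagents that add atoms: none
Why: Wittig olefination with a stabilised α-methyl ylide should give the (E)-trisubstituted enoate selectively.

Step 12
Reactants: 21 the silyloxy enoate
Product: 22 (2E)-4-[(tert-butyldimethylsilyl)oxy]-2-methylbut-2-enoic acid
Conditions: LiOH·H2O, THF/MeOH/H2O, rt; then aq. HCl to pH 4–5, 0 °C
Reagents that add atoms: lithium hydroxide, [Li+].[OH-]
Why: Ester saponification, to which the primary silyl ether and the alkene geometry are stable at room temperature.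

Step 13
Reactants: 22 the silyloxy enoic acid; 23 putrescine
Product: 25 (2E)-N-(4-aminobutyl)-4-[(tert-butyldimethylsilyl)oxy]-2-methylbut-2-enamide, via acyl imidazole 24 (not isolated)
Conditions: 1,1'-carbonyldiimidazole, THF, rt; then added to putrescine (8 equiv), THF, 0 °C → rt
Reagents that add atoms: none
Why: Amide formation through the acyl imidazole, with a large excess of the symmetric diamine to secure monoacylation (the excess is washed out with water).

Step 14
Reactants: 18 the β-keto ester; 25 the side-chain amine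
Product: 26 4-methoxybenzyl (2S,3S,4R)-4-{[4-({(2E)-4-[(tert-butyldimethylsilyl)oxy]-2-methylbut-2-enoyl}amino)butyl]carbamoyl}-6,8-dimethoxy-2-[4-(methoxymethoxy)phenyl]-5-oxo-3-phenyl-2,3,4,5-tetrahydro-1-benzoxepine-2-carboxylate
Conditions: 25 (1.5 equiv), DMAP (0.3 equiv), toluene, 4 Å molecular sieves, 100 °C
Reagents that add atoms: none
Why: Aminolysis of a β-keto ester (acyl ketene pathway, DMAP-assisted) is selective for the C4 ester because only it is β to a ketone, the hindered electron-rich aryl ketone does not form an enamine, and C4 equilibrates through the enol to the epimer with the amide trans to the C3 phenyl group (4R).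

Step 15
Reactants: 26 the protected amide
Product: 27 (2S,3S,4R)-4-{[4-({(2E)-4-hydroxy-2-methylbut-2-enoyl}amino)butyl]carbamoyl}-2-(4-hydroxyphenyl)-6,8-dimethoxy-5-oxo-3-phenyl-2,3,4,5-tetrahydro-1-benzoxepine-2-carboxylic acid
Conditions: CF3CO2H/CH2Cl2 (1:2), 1,3,5-trimethoxybenzene (10 equiv), H2O (10 equiv), 0 °C → rt; aq. NaHCO3 wash, then pH 3
Reagents that add atoms: none
Why: Acidolysis should remove the 4-methoxybenzyl ester, the methoxymethyl ether and the silyl ether in one operation, the benzyl cation being trapped by a scavenger more nucleophilic than ring A, while the β-keto amide, the enamide and the three stereocentres are stable to acid.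

Compound list
1 | methyl (E)-cinnamate | COC(=O)/C=C/c1ccccc1 | starting material
2 | methyl (2R*,3S*)-2,3-dibromo-3-phenylpropanoate (racemic, one enantiomer drawn) | COC(=O)[C@@H](Br)[C@@H](Br)c1ccccc1 | intermediate
3 | methyl (Z)-2-bromo-3-phenylprop-2-enoate | COC(=O)/C(Br)=C/c1ccccc1 | intermediate
4 | methyl 4-hydroxymandelate (methyl 2-hydroxy-2-(4-hydroxyphenyl)acetate, racemic) | COC(=O)C(O)c1ccc(O)cc1 | starting material
5 | methyl 2-hydroxy-2-[4-(methoxymethoxy)phenyl]acetate (racemic) | COCOc1ccc(cc1)C(O)C(=O)OC | intermediate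
6 | 2-hydroxy-4,6-dimethoxybenzaldehyde | COc1cc(O)c(C=O)c(OC)c1 | starting material
7 | methyl 2-(2-formyl-3,5-dimethoxyphenoxy)-2-[4-(methoxymethoxy)phenyl]acetate (racemic) | COC(=O)C(Oc1cc(OC)cc(OC)c1C=O)c1ccc(OCOC)cc1 | intermediate
8 | trimethylsilyl ether of 9 (S at the carbinol carbon, E alkene) | COc1cc(OC)c(c(c1)OC(c1ccc(OCOC)cc1)C(=O)OC)[C@H](O[Si](C)(C)C)/C(C(=O)OC)=C\c1ccccc1 | intermediate
9 | methyl (2E)-2-[(S)-hydroxy(2,4-dimethoxy-6-{2-methoxy-1-[4-(methoxymethoxy)phenyl]-2-oxoethoxy}phenyl)methyl]-3-phenylprop-2-enoate (both epimers at the aryloxyacetate carbon) | COc1cc(OC)c(c(c1)OC(c1ccc(OCOC)cc1)C(=O)OC)[C@H](O)/C(C(=O)OC)=C\c1ccccc1 | intermediate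
10 | 2-{2-[(1S,2E)-1-hydroxy-2-(methoxycarbonyl)-3-phenylprop-2-en-1-yl]-3,5-dimethoxyphenoxy}-2-[4-(methoxymethoxy)phenyl]acetic acid (both C2 epimers) | COc1cc(OC)c(c(c1)OC(c1ccc(OCOC)cc1)C(=O)O)[C@H](O)/C(C(=O)OC)=C\c1ccccc1 | intermediate
11 | methyl (2E)-2-{(5S)-6,8-dimethoxy-2-[4-(methoxymethoxy)phenyl]-3-oxo-2,3-dihydro-5H-1,4-benzodioxepin-5-yl}-3-phenylprop-2-enoate (both C2 epimers) | COc1cc(OC)c2c(c1)OC(c1ccc(OCOC)cc1)C(=O)O[C@@H]2/C(C(=O)OC)=C\c1ccccc1 | intermediate
12 | methyl (2E)-2-{(5S)-6,8-dimethoxy-2-[4-(methoxymethoxy)phenyl]-3-[(trimethylsilyl)oxy]-5H-1,4-benzodioxepin-5-yl}-3-phenylprop-2-enoate | COc1cc(OC)c2c(c1)OC(c1ccc(OCOC)cc1)=C(O[Si](C)(C)C)O[C@@H]2/C(C(=O)OC)=C\c1ccccc1 | intermediate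
13 | trimethylsilyl (2S,3R)-6,8-dimethoxy-4-(methoxycarbonyl)-2-[4-(methoxymethoxy)phenyl]-3-phenyl-2,3-dihydro-1-benzoxepine-2-carboxylate | COc1cc(OC)c2c(c1)O[C@](C(=O)O[Si](C)(C)C)(c1ccc(OCOC)cc1)[C@H](c1ccccc1)C(C(=O)OC)=C2 | intermediate
14 | (2S,3R)-6,8-dimethoxy-4-(methoxycarbonyl)-2-[4-(methoxymethoxy)phenyl]-3-phenyl-2,3-dihydro-1-benzoxepine-2-carboxylic acid | COc1cc(OC)c2c(c1)O[C@](C(=O)O)(c1ccc(OCOC)cc1)[C@H](c1ccccc1)C(C(=O)OC)=C2 | intermediate
15 | 2-(4-methoxybenzyl) 4-methyl (2S,3R)-6,8-dimethoxy-2-[4-(methoxymethoxy)phenyl]-3-phenyl-2,3-dihydro-1-benzoxepine-2,4-dicarboxylate | COc1cc(OC)c2c(c1)O[C@](C(=O)OCc1ccc(OC)cc1)(c1ccc(OCOC)cc1)[C@H](c1ccccc1)C(C(=O)OC)=C2 | intermediate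
16 | 2-(4-methoxybenzyl) 4-methyl (2S,3S)-6,8-dimethoxy-2-[4-(methoxymethoxy)phenyl]-3-phenyl-5-(4,4,5,5-tetramethyl-1,3,2-dioxaborolan-2-yl)-2,3,4,5-tetrahydro-1-benzoxepine-2,4-dicarboxylate (C4/C5 mixture) | COc1cc(OC)c2c(c1)O[C@](C(=O)OCc1ccc(OC)cc1)(c1ccc(OCOC)cc1)[C@H](c1ccccc1)C(C(=O)OC)C2B1OC(C)(C)C(C)(C)O1 | intermediate
17 | 2-(4-methoxybenzyl) 4-methyl (2S,3S)-5-hydroxy-6,8-dimethoxy-2-[4-(methoxymethoxy)phenyl]-3-phenyl-2,3,4,5-tetrahydro-1-benzoxepine-2,4-dicarboxylate (C4/C5 mixture) | COc1cc(OC)c2c(c1)O[C@](C(=O)OCc1ccc(OC)cc1)(c1ccc(OCOC)cc1)[C@H](c1ccccc1)C(C(=O)OC)C2O | intermediate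
18 | 2-(4-methoxybenzyl) 4-methyl (2S,3S)-6,8-dimethoxy-2-[4-(methoxymethoxy)phenyl]-5-oxo-3-phenyl-2,3,4,5-tetrahydro-1-benzoxepine-2,4-dicarboxylate (C4 epimers) | COc1cc(OC)c2c(c1)O[C@](C(=O)OCc1ccc(OC)cc1)(c1ccc(OCOC)cc1)[C@H](c1ccccc1)C(C(=O)OC)C2=O | intermediate
19 | (tert-butyldimethylsilyloxy)acetaldehyde | CC(C)(C)[Si](C)(C)OCC=O | starting material
20 | ethyl 2-(triphenylphosphoranylidene)propanoate | CCOC(=O)C(C)=P(c1ccccc1)(c1ccccc1)c1ccccc1 | starting material
21 | ethyl (2E)-4-[(tert-butyldimethylsilyl)oxy]-2-methylbut-2-enoate | CCOC(=O)/C(C)=C/CO[Si](C)(C)C(C)(C)C | intermediate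
22 | (2E)-4-[(tert-butyldimethylsilyl)oxy]-2-methylbut-2-enoic acid | OC(=O)/C(C)=C/CO[Si](C)(C)C(C)(C)C | intermediate
23 | putrescine (butane-1,4-diamine) | NCCCCN | starting material
24 | (2E)-4-[(tert-butyldimethylsilyl)oxy]-1-(1H-imidazol-1-yl)-2-methylbut-2-en-1-one | O=C(/C(C)=C/CO[Si](C)(C)C(C)(C)C)n1ccnc1 | intermediate
25 | (2E)-N-(4-aminobutyl)-4-[(tert-butyldimethylsilyl)oxy]-2-methylbut-2-enamide | NCCCCNC(=O)/C(C)=C/CO[Si](C)(C)C(C)(C)C | intermediate
26 | 4-methoxybenzyl (2S,3S,4R)-4-{[4-({(2E)-4-[(tert-butyldimethylsilyl)oxy]-2-methylbut-2-enoyl}amino)butyl]carbamoyl}-6,8-dimethoxy-2-[4-(methoxymethoxy)phenyl]-5-oxo-3-phenyl-2,3,4,5-tetrahydro-1-benzoxepine-2-carboxylate | COc1cc(OC)c2c(c1)O[C@](C(=O)OCc1ccc(OC)cc1)(c1ccc(OCOC)cc1)[C@H](c1ccccc1)[C@@H](C(=O)NCCCCNC(=O)/C(C)=C/CO[Si](C)(C)C(C)(C)C)C2=O | intermediate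
27 | (2S,3S,4R)-4-{[4-({(2E)-4-hydroxy-2-methylbut-2-enoyl}amino)butyl]carbamoyl}-2-(4-hydroxyphenyl)-6,8-dimethoxy-5-oxo-3-phenyl-2,3,4,5-tetrahydro-1-benzoxepine-2-carboxylic acid | COc1cc(OC)c2c(c1)O[C@](C(=O)O)(c1ccc(O)cc1)[C@H](c1ccccc1)[C@@H](C(=O)NCCCCNC(=O)/C(C)=C/CO)C2=O | target

Total step count: 15. Longest linear sequence: 11 steps (steps 2 to 10, then 14 and 15).

Steps most likely to fail

Step 7. Heterolysis of the C5–O bond of the ketene acetal may outrun the concerted shift, or the crowded boat with the inside phenyl group against ring A may be reached too slowly. Either would lead to ion-pair collapse at C5 or to loss of stereochemical fidelity. The fallback makes the same C2–C3 bond by a polar, stepwise route without silylation. It sets out from 11: a base alone (Cs2CO3 in MeCN, or KOtBu in THF, 0 °C → rt) generates the lactone enolate, which adds in conjugate fashion to the β-carbon of the enoate on the face fixed by the lactone tether. This gives, as its ester enolate, the bridged lactone F1. β-Elimination of the C5 carboxylate then opens the lactone bridge, and acidification brings the material back to the route at 14. This is the intramolecular form of the established alkylation of stabilised enolates with Morita–Baylis–Hillman esters. Because C5 stays tetrahedral while the C–C bond forms, neither a C5 cation nor a planar allyl unit is needed.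

Step 4. Facial discrimination of the hindered, chelating aldehyde by the chromium–ligand complex may be incomplete, or alkene geometry may be partly lost at the alkenyl–metal stage. The fallback secures enantiopurity by classical resolution instead of catalysis. It sets out from 9 of insufficient enantiomeric purity (or racemic 9 from a ligand-free coupling), which is taken through steps 5 to 7 unchanged. The resulting acid is treated with 1-phenylethylamine (single enantiomer, chosen so that the (2S,3R)-acid forms the less soluble salt) in EtOAc/iPrOH and the 1-phenylethylammonium carboxylate F2 is crystallised to constant rotation. Partition between EtOAc and pH 4 buffer returns the route to enantiopure 14. Any C3 epimer arising from (Z)-alkene is a diastereomer and should be removed in the same crystallisation.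

Step 9. Addition of the boryl–copper species to the trisubstituted enoate may be slow, because the β-carbon carries the di-ortho-substituted, electron-rich ring A; β-elimination of the C5 oxygen during the oxidative work-up is the second hazard. The fallback introduces the C5 oxygen by electrophilic oxidation of the alkene and removes the surplus C4 oxygen reductively. It sets out from 15: OsO4 (cat.) with N-methylmorpholine N-oxide in acetone/H2O should give the 4,5-diol F3, the donor ring A making the alkene electron-rich enough for osmylation. SmI2 in THF/MeOH (HMPA if required) then cleaves the C–O bond α to the ester, and the route is rejoined at 17 (a C4/C5 mixture, as before).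

Further compounds
F1 | step 7 | bridged lactone: methyl 6,8-dimethoxy-2-[4-(methoxymethoxy)phenyl]-3-phenyl-2,3,4,5-tetrahydro-1-benzoxepine-4-carboxylate whose C2 carboxyl group is still lactonised onto the C5 oxygen (C2–C3 bond formed, C4 unassigned) | COc1cc(OC)c2c(c1)O[C@@]3(c1ccc(OCOC)cc1)C(=O)O[C@@H]2C(C(=O)OC)[C@H]3c1ccccc1
F2 | step 4 | 1-phenylethylammonium (2S,3R)-6,8-dimethoxy-4-(methoxycarbonyl)-2-[4-(methoxymethoxy)phenyl]-3-phenyl-2,3-dihydro-1-benzoxepine-2-carboxylate (enantiopure cation, drawn without its configuration) | COc1cc(OC)c2c(c1)O[C@](C(=O)[O-])(c1ccc(OCOC)cc1)[C@H](c1ccccc1)C(C(=O)OC)=C2.CC([NH3+])c1ccccc1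
F3 | step 9 | 2-(4-methoxybenzyl) 4-methyl (2S,3R)-4,5-dihydroxy-6,8-dimethoxy-2-[4-(methoxymethoxy)phenyl]-3-phenyl-2,3,4,5-tetrahydro-1-benzoxepine-2,4-dicarboxylate (cis-diol, C4/C5 unassigned) | COc1cc(OC)c2c(c1)O[C@](C(=O)OCc1ccc(OC)cc1)(c1ccc(OCOC)cc1)[C@H](c1ccccc1)C(O)(C(=O)OC)C2O
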